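Retrosynthesis: the C2' O-prenyl bond and the O–Si bond on the C6' hydroxymethyl group are cut first. Ring B is then opened at C2'–C3', C4'–C5' and C1'–C2' into methoxyacetylene (C3', C4') and a 4-aryloxycyclobutenone whose ring carbons are C2' (C=O), C5' (prenyl), C6' (CH2O) and C1' (CH–OAr).
The cyclobutenone is cut into a hydroxymethyl anion equivalent (the C6' side-chain carbon), an aryloxyketene (C6' and C1', from the ring A phenol and bromoacetate) and a prenylated ynol ether (C5' and C2').
Enabling feature: ring B carries oxygen on C2' and C4' in a meta relation with the only ring hydrogen (C3') between them, and the ether oxygen on C1' next to C2'. This is the pattern left by a ketene carbon (C2'), an alkoxyacetylene (C3', C4') and an oxygen-bearing vinylketene terminus (C1').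
Forward: ring A is bought complete. The four-membered ring is made by ketene/ynol ether [2+2] cycloaddition and re-functionalised by 1,2-addition and carbonyl transposition. Ring B then arises in one thermal operation, and O-prenylation at C2' and desilylation finish the route.
Stereochemistry: the target has no stereocentre and no stereogenic double bond. The CH–OAr carbon of the cyclobutenones is racemic and becomes aromatic C1'.

Key step: step 10

Abbreviations: prenyl = 3-methylbut-2-en-1-yl; TBS = tert-butyldimethylsilyl; ring A = the benzoate ring; ring B = C1'–C6' as defined above.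
Assumption: (tributylstannyl)methanol 13 is treated as a purchasable reagent (otherwise one step from Bu3SnH, LiN(i-Pr)2 and paraformaldehyde).
Remark on the protecting group: the hydroxymethyl group travels as a silyl ether released by fluoride, so that no oxidant has to meet the benzylic, allylic CH2 of the C5' prenyl group on the electron-rich ring B.

Step 1
Reactants: 1 methyl 2,6-dihydroxybenzoate; 2 prenyl bromide
Product: 3 methyl 2-hydroxy-6-(prenyloxy)benzoate
Conditions: 2 (1.0 equiv), K2CO3 (1.1 equiv), acetone, reflux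
Reagents that add atoms: none
Why: Williamson ether synthesis; after the first alkylation the remaining hydroxyl is held in a hydrogen bond to the ester carbonyl and is much less nucleophilic, so one equivalent of bromide should stop at the monoether.

Step 2
Reactants: 3 methyl 2-hydroxy-6-(prenyloxy)benzoate; 4 methyl bromoacetate
Product: 5 methyl 2-(2-methoxy-2-oxoethoxy)-6-(prenyloxy)benzoate
Conditions: 4 (1.3 equiv), K2CO3, acetone, reflux
Reagents that add atoms: none
Why: Williamson ether synthesis (SN2) with a highly reactive α-bromo ester, run with a weak base so that Dieckmann closure onto the benzoate should not follow.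

Step 3
Reactants: 5 methyl 2-(2-methoxy-2-oxoethoxy)-6-(prenyloxy)benzoate
Product: 6 [2-(methoxycarbonyl)-3-(prenyloxy)phenoxy]acetic acid
Conditions: LiOH·H2O (1.1 equiv), THF/H2O, 0 °C; then 1 M HCl to pH 3, 0 °C
Reagents that add atoms: LiOH (hydroxide oxygen), [Li+].[OH-]
Why: Chemoselective saponification; the unhindered aryloxyacetate ester should be hydrolysed much faster than the benzoate flanked by two ortho oxygen substituents.

Step 4
Reactants: 7 ethoxyacetylene; 2 prenyl bromide
Product: 9 1-ethoxy-5-methylhex-4-en-1-yne, via lithium ethoxyacetylide 8 (not isolated)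
Conditions: n-BuLi, THF, −78 °C; then 2, DMPU, −78 °C to rt
Reagents that add atoms: none
Why: Acetylide alkylation (SN2 at the primary allylic carbon) of the lithiated ynol ether, with a dipolar cosolvent to raise its nucleophilicity.

Step 5
Reactants: 6 [2-(methoxycarbonyl)-3-(prenyloxy)phenoxy]acetic acid; 9 1-ethoxy-5-methylhex-4-en-1-yne
Product: 12 methyl 2-{[2-ethoxy-4-oxo-3-prenylcyclobut-2-en-1-yl]oxy}-6-(prenyloxy)benzoate (racemic), via aryloxyacetyl chloride 10 (not isolated), via aryloxyketene 11 (not isolated)
Conditions: Me2C=C(Cl)NMe2 (1.05 equiv), CH2Cl2, 0 °C to rt; then 9 (1.5 equiv), Et3N (slow addition), CH2Cl2, rt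
Reagents that add atoms: none
Why: Ketene–ynol ether [2+2] cycloaddition; the acid chloride is made with an α-chloroenamine under neutral conditions that spare the prenyl ether, dehydrochlorination gives the aryloxyketene, and the nucleophilic β-carbon of the ynol ether bonds to the ketene carbonyl carbon so that OEt ends β and the prenyl group α to the ketone.

Step 6
Reactants: 13 (tributylstannyl)methanol
Product: 14 tributyl[(1-ethoxyethoxy)methyl]stannane (racemic)
Conditions: ethyl vinyl ether, PPTS (cat.), CH2Cl2, rt
Reagents that add atoms: ethyl vinyl ether, C=COCC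
Why: Acid-catalysed acetalisation of the alcohol with an enol ether gives the stannane precursor of a protected hydroxymethyl anion.

Step 7
Reactants: 14 tributyl[(1-ethoxyethoxy)methyl]stannane; 12 methyl 2-{[2-ethoxy-4-oxo-3-prenylcyclobut-2-en-1-yl]oxy}-6-(prenyloxy)benzoate
Product: 17 methyl 2-{[2-(hydroxymethyl)-4-oxo-3-prenylcyclobut-2-en-1-yl]oxy}-6-(prenyloxy)benzoate (racemic), via (1-ethoxyethoxy)methyllithium 15 (not isolated), via cyclobutenyl carbinol 16 (not isolated)
Conditions: 14 (1.3 equiv), n-BuLi (1.2 equiv), THF, −78 °C; then 12, −78 °C; then 1 M HCl, THF, 0 °C to rt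
Reagents that add atoms: water, O
Why: Tin–lithium exchange and 1,2-addition of the α-alkoxy organolithium to the strained ketone (far more electrophilic than the doubly ortho-substituted benzoate), followed by acid hydrolysis of the β-ethoxy allylic carbinol with 1,3-carbonyl transposition, the acetal being cleaved in the same operation.

Step 8
Reactants: 17 methyl 2-{[2-(hydroxymethyl)-4-oxo-3-prenylcyclobut-2-en-1-yl]oxy}-6-(prenyloxy)benzoate
Product: 18 methyl 2-{[2-(TBS-oxymethyl)-4-oxo-3-prenylcyclobut-2-en-1-yl]oxy}-6-(prenyloxy)benzoate (racemic)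
Conditions: TBSCl, imidazole, CH2Cl2, 0 °C to rt
Reagents that add atoms: tert-butyldimethylsilyl chloride, CC(C)(C)[Si](C)(C)Cl
Why: Silylation of a primary alcohol; the silyl ether should be inert to the thermal step and to K2CO3 alkylation and is later cleaved by fluoride.

Step 9
Reactants: 19 chloroacetaldehyde dimethyl acetal
Product: 21 methoxyacetylene, via sodium methoxyacetylide 20 (not isolated)
Conditions: NaNH2 (3.3 equiv), liquid NH3, −33 °C; NH3 evaporated; then cold saturated aqueous NaCl, −20 °C; distilled into cold toluene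
Reagents that add atoms: none
Why: Base-induced double elimination (methanol, then HCl) gives the alkynyl ether as its sodium acetylide, which is protonated and distilled off as the volatile ynol ether.

Step 10
Reactants: 18 methyl 2-{[2-(TBS-oxymethyl)-4-oxo-3-prenylcyclobut-2-en-1-yl]oxy}-6-(prenyloxy)benzoate; 21 methoxyacetylene
Product: 26 methyl 2-[2-hydroxy-4-methoxy-5-prenyl-6-(TBS-oxymethyl)phenoxy]-6-(prenyloxy)benzoate (ring B numbering), via vinylketene 22 (not isolated), via 4-alkenylcyclobutenone 23 (not isolated), via dienylketene 24 (not isolated), via cyclohexa-2,4-dienone 25 (not isolated)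
Conditions: 21 (3 equiv), toluene, sealed tube, 80 °C then 110 °C
Reagents that add atoms: none
Why: Heating opens the cyclobutenone by 4π electrocyclic cleavage of the C(=O)–CH(OAr) bond to vinylketene 22, whose ketene C=C undergoes [2+2] cycloaddition with methoxyacetylene to give 23, which reopens (4π) to dienylketene 24 and closes by 6π electrocyclisation to dienone 25, tautomerising to phenol 26. The closest known reaction type is the Danheiser benzannulation of cyclobutenones with alkoxyacetylenes to resorcinol monoethers; the aryloxy group on the sp3 carbon is an added donor that should ease the first ring opening and rotate outward. Ring B is closed by a thermally allowed disrotatory 6π electrocyclisation between the ketene carbon (C2') and the aryloxy-bearing terminus (C1'), after C2'–C3' and C4'–C5' have been made in the polar [2+2] step that closes the transient four-membered ring of 23. No stereocentre is created, the racemic CH(OAr) carbon becoming aromatic C1'. The step needs regioselectivity in the [2+2], secured by the polarity of the ynol ether (its unsubstituted β-carbon bonds to the electrophilic ketene carbonyl carbon, so OMe ends at C4' and the free hydroxyl at C2'), and chemoselectivity for the electron-rich alkyne over the two unactivated prenyl alkenes, secured by the large gap in nucleophilicity. The hydrogen on C1' of 25 ensures aromatisation.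

Step 11
Reactants: 26 methyl 2-[2-hydroxy-4-methoxy-5-prenyl-6-(TBS-oxymethyl)phenoxy]-6-(prenyloxy)benzoate; 2 prenyl bromide
Product: 27 methyl 2-[4-methoxy-5-prenyl-2-(prenyloxy)-6-(TBS-oxymethyl)phenoxy]-6-(prenyloxy)benzoate
Conditions: 2 (1.5 equiv), K2CO3, acetone, 50 °C
Reagents that add atoms: none
Why: Williamson O-alkylation of the only free phenol in the molecule.

Step 12
Reactants: 27 methyl 2-[4-methoxy-5-prenyl-2-(prenyloxy)-6-(TBS-oxymethyl)phenoxy]-6-(prenyloxy)benzoate
Product: 28 methyl 2-[6-(hydroxymethyl)-4-methoxy-5-prenyl-2-(prenyloxy)phenoxy]-6-(prenyloxy)benzoate (target)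
Conditions: Bu4NF, THF, 0 °C to rt
Reagents that add atoms: none
Why: Fluoride-induced cleavage of the silyl ether (Si–F bond formation) should leave the hindered ester, the aryl prenyl ethers and the alkenes untouched.

Compound list
1 | methyl 2,6-dihydroxybenzoate | COC(=O)c1c(O)cccc1O | starting material
2 | prenyl bromide (1-bromo-3-methylbut-2-ene) | CC(C)=CCBr | starting material
3 | methyl 2-hydroxy-6-[(3-methylbut-2-en-1-yl)oxy]benzoate | COC(=O)c1c(O)cccc1OCC=C(C)C | intermediate
4 | methyl bromoacetate | COC(=O)CBr | starting material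
5 | methyl 2-(2-methoxy-2-oxoethoxy)-6-[(3-methylbut-2-en-1-yl)oxy]benzoate | COC(=O)COc1cccc(OCC=C(C)C)c1C(=O)OC | intermediate
6 | {2-(methoxycarbonyl)-3-[(3-methylbut-2-en-1-yl)oxy]phenoxy}acetic acid | OC(=O)COc1cccc(OCC=C(C)C)c1C(=O)OC | intermediate
7 | ethoxyacetylene (ethoxyethyne) | CCOC#C | starting material
8 | lithium ethoxyacetylide | [Li]C#COCC | intermediate (not isolated)
9 | 1-ethoxy-5-methylhex-4-en-1-yne | CCOC#CCC=C(C)C | intermediate
10 | methyl 2-(2-chloro-2-oxoethoxy)-6-[(3-methylbut-2-en-1-yl)oxy]benzoate (aryloxyacetyl chloride) | ClC(=O)COc1cccc(OCC=C(C)C)c1C(=O)OC | intermediate (not isolated)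
11 | methyl 2-[(2-oxoethenyl)oxy]-6-[(3-methylbut-2-en-1-yl)oxy]benzoate (aryloxyketene) | O=C=COc1cccc(OCC=C(C)C)c1C(=O)OC | intermediate (not isolated)
12 | methyl 2-{[2-ethoxy-3-(3-methylbut-2-en-1-yl)-4-oxocyclobut-2-en-1-yl]oxy}-6-[(3-methylbut-2-en-1-yl)oxy]benzoate, racemic | CCOC1=C(CC=C(C)C)C(=O)C1Oc1cccc(OCC=C(C)C)c1C(=O)OC | intermediate
13 | (tributylstannyl)methanol | CCCC[Sn](CCCC)(CCCC)CO | starting material
14 | tributyl[(1-ethoxyethoxy)methyl]stannane, racemic | CCCC[Sn](CCCC)(CCCC)COC(C)OCC | intermediate
15 | [(1-ethoxyethoxy)methyl]lithium | [Li]COC(C)OCC | intermediate (not isolated)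
16 | methyl 2-{[2-ethoxy-4-[(1-ethoxyethoxy)methyl]-4-hydroxy-3-(3-methylbut-2-en-1-yl)cyclobut-2-en-1-yl]oxy}-6-[(3-methylbut-2-en-1-yl)oxy]benzoate (present as its lithium alkoxide until acid is added; mixture of racemic diastereomers) | CCOC1=C(CC=C(C)C)C(O)(COC(C)OCC)C1Oc1cccc(OCC=C(C)C)c1C(=O)OC | intermediate (not isolated)
17 | methyl 2-{[2-(hydroxymethyl)-3-(3-methylbut-2-en-1-yl)-4-oxocyclobut-2-en-1-yl]oxy}-6-[(3-methylbut-2-en-1-yl)oxy]benzoate, racemic | O=C1C(CC=C(C)C)=C(CO)C1Oc1cccc(OCC=C(C)C)c1C(=O)OC | intermediate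
18 | methyl 2-{[2-({[tert-butyl(dimethyl)silyl]oxy}methyl)-3-(3-methylbut-2-en-1-yl)-4-oxocyclobut-2-en-1-yl]oxy}-6-[(3-methylbut-2-en-1-yl)oxy]benzoate, racemic | O=C1C(CC=C(C)C)=C(CO[Si](C)(C)C(C)(C)C)C1Oc1cccc(OCC=C(C)C)c1C(=O)OC | intermediate
19 | chloroacetaldehyde dimethyl acetal (2-chloro-1,1-dimethoxyethane) | COC(CCl)OC | starting material
20 | sodium methoxyacetylide | [Na+].[C-]#COC | intermediate (not isolated)
21 | methoxyacetylene (methoxyethyne) | COC#C | intermediate
22 | methyl 2-{[2-({[tert-butyl(dimethyl)silyl]oxy}methyl)-3-(3-methylbut-2-en-1-yl)-4-oxobuta-1,3-dien-1-yl]oxy}-6-[(3-methylbut-2-en-1-yl)oxy]benzoate (vinylketene; aryloxy group trans to the ketene carbon) | O=C=C(CC=C(C)C)/C(CO[Si](C)(C)C(C)(C)C)=C/Oc1cccc(OCC=C(C)C)c1C(=O)OC | intermediate (not isolated)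
23 | methyl 2-{[2-({[tert-butyl(dimethyl)silyl]oxy}methyl)-2-[2-methoxy-1-(3-methylbut-2-en-1-yl)-4-oxocyclobut-2-en-1-yl]ethenyl]oxy}-6-[(3-methylbut-2-en-1-yl)oxy]benzoate, racemic | O=C1C=C(OC)C1(CC=C(C)C)/C(CO[Si](C)(C)C(C)(C)C)=C/Oc1cccc(OCC=C(C)C)c1C(=O)OC | intermediate (not isolated)
24 | methyl 2-{[2-({[tert-butyl(dimethyl)silyl]oxy}methyl)-4-methoxy-3-(3-methylbut-2-en-1-yl)-6-oxohexa-1,3,5-trien-1-yl]oxy}-6-[(3-methylbut-2-en-1-yl)oxy]benzoate (dienylketene; ketene arm and aryloxyvinyl group cis on the central double bond) | O=C=C/C(OC)=C(CC=C(C)C)\C(CO[Si](C)(C)C(C)(C)C)=C\Oc1cccc(OCC=C(C)C)c1C(=O)OC | intermediate (not isolated)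
25 | methyl 2-{[2-({[tert-butyl(dimethyl)silyl]oxy}methyl)-4-methoxy-3-(3-methylbut-2-en-1-yl)-6-oxocyclohexa-2,4-dien-1-yl]oxy}-6-[(3-methylbut-2-en-1-yl)oxy]benzoate, racemic | O=C1C=C(OC)C(CC=C(C)C)=C(CO[Si](C)(C)C(C)(C)C)C1Oc1cccc(OCC=C(C)C)c1C(=O)OC | intermediate (not isolated)
26 | methyl 2-[2-({[tert-butyl(dimethyl)silyl]oxy}methyl)-6-hydroxy-4-methoxy-3-(3-methylbut-2-en-1-yl)phenoxy]-6-[(3-methylbut-2-en-1-yl)oxy]benzoate | COC(=O)c1c(OCC=C(C)C)cccc1Oc1c(O)cc(OC)c(CC=C(C)C)c1CO[Si](C)(C)C(C)(C)C | intermediate
27 | methyl 2-{2-({[tert-butyl(dimethyl)silyl]oxy}methyl)-4-methoxy-3-(3-methylbut-2-en-1-yl)-6-[(3-methylbut-2-en-1-yl)oxy]phenoxy}-6-[(3-methylbut-2-en-1-yl)oxy]benzoate | COC(=O)c1c(OCC=C(C)C)cccc1Oc1c(OCC=C(C)C)cc(OC)c(CC=C(C)C)c1CO[Si](C)(C)C(C)(C)C | intermediate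
28 | methyl 2-{2-(hydroxymethyl)-4-methoxy-3-(3-methylbut-2-en-1-yl)-6-[(3-methylbut-2-en-1-yl)oxy]phenoxy}-6-[(3-methylbut-2-en-1-yl)oxy]benzoate (CNP0500611.0) | COC(=O)c1c(OCC=C(C)C)cccc1Oc1c(OCC=C(C)C)cc(OC)c(CC=C(C)C)c1CO | target

Total step count: 12.
Longest linear sequence: 9 steps (steps 1, 2, 3, 5, 7, 8, 10, 11, 12); steps 4, 6 and 9 are side branches.

Steps most likely to fail

Step 10. The free vinylketene may be lost to self-condensation, or to acylation of phenol already formed, before the volatile and only moderately nucleophilic methoxyacetylene intercepts it. The fallback sets out from 18 and comes back at 23, and through it at 26. It brings in C3' and C4' at the ketene acetal oxidation level and separates capture from aromatisation. Heating 18 with 1,1-dimethoxyethene (commercial, higher boiling, far more nucleophilic) in toluene at 80 °C should give, by [2+2] cycloaddition of the vinylketene with the ketene acetal, the 3,3-dimethoxycyclobutanone that carries on C2 the prenyl group and the 2-aryloxy-1-(TBS-oxymethyl)vinyl group, F1. Elimination of methanol from it on basic Al2O3 in CH2Cl2 at rt should give the 3-methoxy-4-alkenylcyclobutenone 23, now isolated. Heating 23 alone in toluene at 110 °C completes the 4π opening and 6π closure to 26, with no phenol present while the vinylketene is free.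

Step 5. The aryloxyketene is generated beside a benzoate ester and in the presence of amine. It may condense with itself, or its ammonium enolate may close onto the neighbouring ester (Dieckmann-type), faster than it meets the internal ynol ether. The fallback sets out from 9 and 3 and comes back at 12. It attaches the ring A oxygen after the four-membered ring exists. Chloroacetyl chloride and Et3N in the presence of 9 (CH2Cl2, rt) generate chloroketene F2, whose [2+2] adduct with the same regiochemistry is 4-chloro-3-ethoxy-2-prenylcyclobut-2-en-1-one F3. SN2 substitution at its α-chloro ketone carbon by the phenoxide of 3 (Cs2CO3, DMF, rt) should then give 12.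

Step 7. The strongly basic α-alkoxy organolithium may attack the benzoate or abstract a proton instead of adding to the ketone, and an acid step that has to perform two unmasking events may degrade the aryl prenyl ether. The fallback sets out from 12 and comes back at 17. It uses a Grignard-based hydroxymethyl anion equivalent and unmasks the carbinol under mildly basic conditions. (Chloromethyl)dimethyl(propan-2-yloxy)silane and Mg in THF give {[dimethyl(propan-2-yloxy)silyl]methyl}magnesium chloride F4. Its 1,2-addition to 12 at 0 °C gives the β-hydroxysilane adduct F5. Tamao–Fleming oxidation (H2O2, KF, KHCO3, THF/MeOH, rt) converts the C–Si bond into C–OH and gives the 1-(hydroxymethyl)cyclobutenol F6. Brief treatment with dilute HCl in THF at 0 °C then only has to effect the carbonyl transposition to 17.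

Further compounds
F1 | step 10 | methyl 2-{[2-({[tert-butyl(dimethyl)silyl]oxy}methyl)-2-[2,2-dimethoxy-1-(3-methylbut-2-en-1-yl)-4-oxocyclobutyl]ethenyl]oxy}-6-[(3-methylbut-2-en-1-yl)oxy]benzoate, racemic | O=C1CC(OC)(OC)C1(CC=C(C)C)/C(CO[Si](C)(C)C(C)(C)C)=C/Oc1cccc(OCC=C(C)C)c1C(=O)OC
F2 | step 5 | chloroketene | O=C=CCl
F3 | step 5 | 4-chloro-3-ethoxy-2-(3-methylbut-2-en-1-yl)cyclobut-2-en-1-one, racemic | CCOC1=C(CC=C(C)C)C(=O)C1Cl
F4 | step 7 | {[dimethyl(propan-2-yloxy)silyl]methyl}magnesium chloride | CC(C)O[Si](C)(C)C[Mg]Cl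
F5 | step 7 | methyl 2-{[4-{[dimethyl(propan-2-yloxy)silyl]methyl}-2-ethoxy-4-hydroxy-3-(3-methylbut-2-en-1-yl)cyclobut-2-en-1-yl]oxy}-6-[(3-methylbut-2-en-1-yl)oxy]benzoate, mixture of racemic diastereomers | CCOC1=C(CC=C(C)C)C(O)(C[Si](C)(C)OC(C)C)C1Oc1cccc(OCC=C(C)C)c1C(=O)OC
F6 | step 7 | methyl 2-{[2-ethoxy-4-hydroxy-4-(hydroxymethyl)-3-(3-methylbut-2-en-1-yl)cyclobut-2-en-1-yl]oxy}-6-[(3-methylbut-2-en-1-yl)oxy]benzoate, mixture of racemic diastereomers | CCOC1=C(CC=C(C)C)C(O)(CO)C1Oc1cccc(OCC=C(C)C)c1C(=O)OC
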